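**Retrosynthetic overview**
- The strategy rests on the 7-oxabicyclo[2.2.1]heptane core: its two tertiary ether carbons, C1 (methyl, next to C2–Br) and C4 (cyclohexyl-bearing), sit 1,4 across a six-membered ring. The O7 bridge is therefore a 1,4-endoperoxide minus one oxygen: 20 ⇐ 18 (PPh3) ⇐ 17 (diimide).
- 17 ⇐ 2-bromo-1,3-diene 16 + singlet oxygen, [4+2] across the diene termini C1/C4.
- 16 ⇐ dienyl triflate 14 ⇐ enone 12 (kinetic α′-enolate); 12 ⇐ vinyl ketone 8 + 3-methylpentane-2,4-dione (Michael addition, deacetylative aldol).
- 8 ⇐ Weinreb amide 7 ⇐ Appel inversion of cis-hydroxy amide 6 ⇐ lactone 5 ⇐ CBS reduction and epimerising lactonisation of keto ester 3 ⇐ ethyl 4-oxocyclohexanecarboxylate 1.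
- Ring order: bromodimethylcyclohexane (from 1), then the cyclohexadiene (annulation), then the 2,3-dioxabicyclo[2.2.2]octene (1O2), then contraction to the 7-oxabicyclo[2.2.1]heptane.

Key step: step 12

Remark: 3 is used as the racemate; the catalyst in step 2 sets C4 in both enantiomers and step 3 converges the C1 epimers, so no resolution is required.
Remark: the diene faces in step 12 are differentiated only by C1′; the bridgehead diastereomer of 17 is expected as a co-product and is removed by chromatography at that stage.

**Step 1**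
Reactants: 1 ethyl 4-oxocyclohexane-1-carboxylate
Product: 3 rac-ethyl 3,3-dimethyl-4-oxocyclohexane-1-carboxylate, via ethyl 3-methyl-4-oxocyclohexane-1-carboxylate 2 (not isolated)
Conditions: t-BuOK (2.2 equiv), MeI (2.5 equiv), THF, 0 °C → rt
Reagents that add atoms: iodomethane, CI
Why: Double α-methylation of the ketone through its equilibrating potassium enolates (the ketone is far more acidic than the ester); the second methyl should enter at the already substituted carbon via the more substituted enolate, and 3,5-dimethyl or over-methylated material is removed by chromatography.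

**Step 2**
Reactants: 3 rac-ethyl 3,3-dimethyl-4-oxocyclohexane-1-carboxylate
Product: 4 ethyl (4R)-4-hydroxy-3,3-dimethylcyclohexane-1-carboxylate (both C1 epimers)
Conditions: (S)-2-methyl-CBS-oxazaborolidine (10 mol %), BH3·SMe2, THF, −20 °C; MeOH quench
Reagents that add atoms: none
Why: Corey–Bakshi–Shibata reduction, in which the catalyst distinguishes the quaternary C3 flank (large) from the C5 methylene (small), so hydride should reach the same carbonyl face in both enantiomers of 3 and set C4 as R under catalyst control, independent of the remote C1 centre.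

**Step 3**
Reactants: 4 ethyl (4R)-4-hydroxy-3,3-dimethylcyclohexane-1-carboxylate
Product: 5 (1R,4S)-6,6-dimethyl-2-oxabicyclo[2.2.2]octan-3-one
Conditions: t-BuOK (10 mol %), xylene, 140 °C, EtOH distilled off
Reagents that add atoms: none
Why: Base-catalysed intramolecular transesterification (lactonisation): only the cis hydroxy ester can close the boat lactone, while the trans isomer epimerises at C1 through its ester enolate and is drawn into 5 as ethanol leaves, so C1 is fixed cis to the C4 oxygen; crystallisation of 5 should raise the enantiomeric purity.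

**Step 4**
Reactants: 5 (1R,4S)-6,6-dimethyl-2-oxabicyclo[2.2.2]octan-3-one
Product: 6 (1S,4R)-4-hydroxy-N-methoxy-N,3,3-trimethylcyclohexane-1-carboxamide
Conditions: MeNH(OMe)·HCl, AlMe3, CH2Cl2, 0 °C → rt; Rochelle salt work-up
Reagents that add atoms: N,O-dimethylhydroxylamine hydrochloride, CNOC.Cl
Why: Weinreb aminolysis of the strained lactone with the aluminium amide formed in the flask; acyl–oxygen cleavage leaves both stereocentres untouched and gives the cis hydroxy amide.

**Step 5**
Reactants: 6 (1S,4R)-4-hydroxy-N-methoxy-N,3,3-trimethylcyclohexane-1-carboxamide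
Product: 7 (1S,4S)-4-bromo-N-methoxy-N,3,3-trimethylcyclohexane-1-carboxamide
Conditions: CBr4, PPh3, CH2Cl2, 0 → 40 °C
Reagents that add atoms: carbon tetrabromide, BrC(Br)(Br)Br
Why: Appel reaction: the amide is locked equatorial (an axial C1 substituent would clash with the axial C3 methyl), so the C4 hydroxyl is axial and bromide should displace its activated form with inversion (SN2) to the equatorial (4S) bromide trans to C1; axial-OH to equatorial-Br next to a gem-dimethyl carbon is the geometry in which this substitution is known to work.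

**Step 6**
Reactants: 7 (1S,4S)-4-bromo-N-methoxy-N,3,3-trimethylcyclohexane-1-carboxamide
Product: 8 1-[(1S,4S)-4-bromo-3,3-dimethylcyclohexyl]prop-2-en-1-one
Conditions: CH2=CHMgBr, THF, −78 → 0 °C; inverse quench into cold 1 M HCl
Reagents that add atoms: vinylmagnesium bromide, C=C[Mg]Br
Why: Weinreb ketone synthesis stops at mono-addition; the cold acidic quench protonates the released amine so that it cannot add to the enone, and neither C1′ nor the hindered secondary bromide should be affected at this temperature.

**Step 7**
Reactants: 8 1-[(1S,4S)-4-bromo-3,3-dimethylcyclohexyl]prop-2-en-1-one; 9 3-methylpentane-2,4-dione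
Product: 10 3-{3-[(1S,4S)-4-bromo-3,3-dimethylcyclohexyl]-3-oxopropyl}-3-methylpentane-2,4-dione
Conditions: Et3N (10 mol %), MeCN, rt
Reagents that add atoms: none
Why: Amine-catalysed Michael addition of the acidic 1,3-diketone to the unhindered vinyl ketone; the base is too weak to enolise the ketone toward C1′, so the trans ring configuration is kept.

**Step 8**
Reactants: 10 3-{3-[(1S,4S)-4-bromo-3,3-dimethylcyclohexyl]-3-oxopropyl}-3-methylpentane-2,4-dione
Product: 12 3-[(1S,4S)-4-bromo-3,3-dimethylcyclohexyl]-6-methylcyclohex-2-en-1-one (both C6 epimers), via 1,5-diketone 11 (not isolated)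
Conditions: NaOMe (0.5 equiv), MeOH, 0 °C → rt, short reaction time
Reagents that add atoms: none
Why: Methoxide removes one acetyl group of the non-enolisable 1,3-diketone (retro-Claisen) and the methyl ketone of 11 then closes on the cyclohexyl ketone by intramolecular aldol condensation (the final stage of a Robinson annulation); mild base and short exposure are chosen to limit enolisation toward C1′, and the C6 methyl centre is formed as an inconsequential mixture.

**Step 9**
Reactants: 12 3-[(1S,4S)-4-bromo-3,3-dimethylcyclohexyl]-6-methylcyclohex-2-en-1-one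
Product: 14 5-[(1S,4S)-4-bromo-3,3-dimethylcyclohexyl]-2-methylcyclohexa-1,5-dien-1-yl trifluoromethanesulfonate, via lithium dienolate 13 (not isolated)
Conditions: LDA, THF, −78 °C; PhNTf2, −78 → 0 °C; aq. NH4Cl
Reagents that add atoms: N-phenylbis(trifluoromethanesulfonimide), O=S(=O)(N(c1ccccc1)S(=O)(=O)C(F)(F)F)C(F)(F)F
Why: Kinetic α′-deprotonation of the enone gives the cross-conjugated dienolate (both C6 epimers converge, the γ-hydrogen at C1′ is not touched) and O-triflation fixes both double bonds exactly where the target diene needs them.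

**Step 10**
Reactants: 14 5-[(1S,4S)-4-bromo-3,3-dimethylcyclohexyl]-2-methylcyclohexa-1,5-dien-1-yl trifluoromethanesulfonate
Product: 15 {5-[(1S,4S)-4-bromo-3,3-dimethylcyclohexyl]-2-methylcyclohexa-1,5-dien-1-yl}(trimethyl)stannane
Conditions: Me3SnSnMe3, Pd(PPh3)4 (5 mol %), LiCl, THF, 60 °C
Reagents that add atoms: hexamethylditin, C[Sn](C)(C)[Sn](C)(C)C
Why: Pd(0)-catalysed stannylation of an enol triflate (Stille-type coupling with a distannane); the unactivated, hindered secondary alkyl bromide should not undergo oxidative addition under these conditions.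

**Step 11**
Reactants: 15 {5-[(1S,4S)-4-bromo-3,3-dimethylcyclohexyl]-2-methylcyclohexa-1,5-dien-1-yl}(trimethyl)stannane
Product: 16 2-bromo-4-[(1S,4S)-4-bromo-3,3-dimethylcyclohexyl]-1-methylcyclohexa-1,3-diene
Conditions: NBS, CH2Cl2, −78 → 0 °C, dark
Reagents that add atoms: N-bromosuccinimide, O=C1CCC(=O)N1Br
Why: Bromodestannylation: electrophilic ipso attack at the tin-bearing carbon (β-tin-stabilised cation) replaces SnMe3 by Br without moving the diene.

**Step 12**
Reactants: 16 2-bromo-4-[(1S,4S)-4-bromo-3,3-dimethylcyclohexyl]-1-methylcyclohexa-1,3-diene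
Product: 17 (1R,4R)-5-bromo-1-[(1S,4S)-4-bromo-3,3-dimethylcyclohexyl]-4-methyl-2,3-dioxabicyclo[2.2.2]oct-5-ene
Conditions: O2, tetraphenylporphyrin (1 mol %), CH2Cl2, hν (LED, > 500 nm), −30 °C
Reagents that add atoms: dioxygen, O=O
Why: Sensitised O2 gives singlet oxygen, which should add suprafacially to the ring-locked s-cis diene of 16 in a concerted [4+2] cycloaddition, forming the C–O bonds at the diene termini C1 (methyl) and C4 (cyclohexyl) and leaving C2(Br)=C3 as the two-carbon bridge C5=C6 of 17. The closest known case is the dye-sensitised photooxygenation of α-terpinene to ascaridole, of which 16 is the 2-bromo analogue; bromine on an internal diene carbon lowers the diene's reactivity but should not suppress it. The one new ring, the six-membered 1,2-dioxene that completes the 2,3-dioxabicyclo[2.2.2]oct-5-ene, is closed by cycloaddition, with both C–O bonds coming from one O2 molecule. The two new stereocentres are the bridgeheads: their mutual cis relation follows from suprafacial addition, and their absolute sense depends on the diene face attacked, which only the C1′ centre on the diene terminus can bias; with C1′–H eclipsing the C3=C4 bond, attack on the face flanked by C6′H2 and not by the C2′H2–CMe2 branch leads to (1R,4R)-17. The step needs [4+2] over ene chemoselectivity, which the cisoid diene with fully alkylated termini should provide, and π-facial selectivity, which is expected to be weak, so the (1S,4S) bridgehead diastereomer has to be separated. Both bridgeheads are fully substituted, so base-induced Kornblum–DeLaMare cleavage is not possible and the peroxide can be carried on.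

**Step 13**
Reactants: 17 (1R,4R)-5-bromo-1-[(1S,4S)-4-bromo-3,3-dimethylcyclohexyl]-4-methyl-2,3-dioxabicyclo[2.2.2]oct-5-ene
Product: 18 (1S,4R,5R)-5-bromo-1-[(1S,4S)-4-bromo-3,3-dimethylcyclohexyl]-4-methyl-2,3-dioxabicyclo[2.2.2]octane
Conditions: dipotassium azodicarboxylate (excess, in portions), AcOH, MeOH/CH2Cl2, 0 °C → rt
Reagents that add atoms: none
Why: Diimide reduction transfers H2 concertedly and syn to the strained C5=C6 bond without cleaving the O–O bond (as for ascaridole → dihydroascaridole); diimide should approach from the face flanked by the hydrogen-free peroxide bridge, not the C7–C8 ethano bridge, so that bromine at the new C5 stereocentre is left anti to the peroxide, to be confirmed by NOE.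

**Step 14**
Reactants: 18 (1S,4R,5R)-5-bromo-1-[(1S,4S)-4-bromo-3,3-dimethylcyclohexyl]-4-methyl-2,3-dioxabicyclo[2.2.2]octane
Product: 20 (1R,2R,4S)-2-bromo-4-[(1S,4S)-4-bromo-3,3-dimethylcyclohexyl]-1-methyl-7-oxabicyclo[2.2.1]heptane (target), via dioxaphosphorane 19 (not isolated)
Conditions: PPh3, toluene, rt → 80 °C
Reagents that add atoms: none
Why: Phosphine deoxygenation of a saturated endoperoxide (as for dihydroascaridole → 1,4-cineole): PPh3 inserts into the O–O bond, the phosphorane ionises at the bromine-free, cyclohexyl-bearing tertiary C–O bond, and the oxygen on the methyl-bearing carbon recloses on the same ring face with loss of Ph3P=O; the methyl-bearing bridgehead and the C–Br centre are untouched, and elimination to unsaturated alcohols is the expected side reaction.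

**Compound list**
1 | ethyl 4-oxocyclohexane-1-carboxylate | CCOC(=O)C1CCC(=O)CC1 | starting material
2 | ethyl 3-methyl-4-oxocyclohexane-1-carboxylate (stereoisomer mixture, not isolated) | CCOC(=O)C1CCC(=O)C(C)C1 | intermediate
3 | rac-ethyl 3,3-dimethyl-4-oxocyclohexane-1-carboxylate | CCOC(=O)C1CCC(=O)C(C)(C)C1 | intermediate
4 | ethyl (4R)-4-hydroxy-3,3-dimethylcyclohexane-1-carboxylate (both C1 epimers) | CC1(C)CC(C(=O)OCC)CC[C@H]1O | intermediate
5 | (1R,4S)-6,6-dimethyl-2-oxabicyclo[2.2.2]octan-3-one | CC1(C)C[C@@H]2CC[C@H]1OC2=O | intermediate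
6 | (1S,4R)-4-hydroxy-N-methoxy-N,3,3-trimethylcyclohexane-1-carboxamide (cis) | CC1(C)C[C@@H](C(=O)N(C)OC)CC[C@H]1O | intermediate
7 | (1S,4S)-4-bromo-N-methoxy-N,3,3-trimethylcyclohexane-1-carboxamide (trans) | CC1(C)C[C@@H](C(=O)N(C)OC)CC[C@@H]1Br | intermediate
8 | 1-[(1S,4S)-4-bromo-3,3-dimethylcyclohexyl]prop-2-en-1-one | CC1(C)C[C@@H](C(=O)C=C)CC[C@@H]1Br | intermediate
9 | 3-methylpentane-2,4-dione | CC(=O)C(C)C(C)=O | starting material
10 | 3-{3-[(1S,4S)-4-bromo-3,3-dimethylcyclohexyl]-3-oxopropyl}-3-methylpentane-2,4-dione | CC1(C)C[C@@H](C(=O)CCC(C)(C(C)=O)C(C)=O)CC[C@@H]1Br | intermediate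
11 | 1-[(1S,4S)-4-bromo-3,3-dimethylcyclohexyl]-4-methylhexane-1,5-dione (C4 epimers, not isolated) | CC1(C)C[C@@H](C(=O)CCC(C)C(C)=O)CC[C@@H]1Br | intermediate
12 | 3-[(1S,4S)-4-bromo-3,3-dimethylcyclohexyl]-6-methylcyclohex-2-en-1-one (both C6 epimers) | CC1(C)C[C@@H](C2=CC(=O)C(C)CC2)CC[C@@H]1Br | intermediate
13 | lithium 5-[(1S,4S)-4-bromo-3,3-dimethylcyclohexyl]-2-methylcyclohexa-1,5-dien-1-olate (not isolated) | CC1(C)C[C@@H](C2=CC(O[Li])=C(C)CC2)CC[C@@H]1Br | intermediate
14 | 5-[(1S,4S)-4-bromo-3,3-dimethylcyclohexyl]-2-methylcyclohexa-1,5-dien-1-yl trifluoromethanesulfonate | CC1(C)C[C@@H](C2=CC(OS(=O)(=O)C(F)(F)F)=C(C)CC2)CC[C@@H]1Br | intermediate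
15 | {5-[(1S,4S)-4-bromo-3,3-dimethylcyclohexyl]-2-methylcyclohexa-1,5-dien-1-yl}(trimethyl)stannane | CC1(C)C[C@@H](C2=CC([Sn](C)(C)C)=C(C)CC2)CC[C@@H]1Br | intermediate
16 | 2-bromo-4-[(1S,4S)-4-bromo-3,3-dimethylcyclohexyl]-1-methylcyclohexa-1,3-diene | CC1(C)C[C@@H](C2=CC(Br)=C(C)CC2)CC[C@@H]1Br | intermediate
17 | (1R,4R)-5-bromo-1-[(1S,4S)-4-bromo-3,3-dimethylcyclohexyl]-4-methyl-2,3-dioxabicyclo[2.2.2]oct-5-ene | CC1(C)C[C@@H]([C@@]23CC[C@@](C)(OO2)C(Br)=C3)CC[C@@H]1Br | intermediate
18 | (1S,4R,5R)-5-bromo-1-[(1S,4S)-4-bromo-3,3-dimethylcyclohexyl]-4-methyl-2,3-dioxabicyclo[2.2.2]octane (Br anti to the peroxide bridge) | CC1(C)C[C@@H]([C@@]23CC[C@@](C)(OO2)[C@H](Br)C3)CC[C@@H]1Br | intermediate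
19 | 6-bromo-1-[(1S,4S)-4-bromo-3,3-dimethylcyclohexyl]-5-methyl-3,3,3-triphenyl-2,4-dioxa-3λ5-phosphabicyclo[3.2.2]nonane (configuration as in 18, not isolated) | CC1(C)C[C@@H]([C@@]23CC[C@@](C)(OP(c4ccccc4)(c4ccccc4)(c4ccccc4)O2)[C@H](Br)C3)CC[C@@H]1Br | intermediate
20 | (1R,2R,4S)-2-bromo-4-[(1S,4S)-4-bromo-3,3-dimethylcyclohexyl]-1-methyl-7-oxabicyclo[2.2.1]heptane (Br endo, anti to O7) | CC1(C)C[C@@H]([C@@]23CC[C@@](C)(O2)[C@H](Br)C3)CC[C@@H]1Br | target

Total step count: 14
Longest linear sequence: 14 steps (1 → 20)

**Steps most likely to fail**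

Step 13. Hydrogen transfer to the bromine-bearing trisubstituted double bond may be too slow, so that diimide is lost to disproportionation. Alternatively, hydrogen may arrive from the ethano-bridge face, which would leave bromine syn to the peroxide and lead to the C2 epimer of the target. The fallback sets out from 17 and comes back at 20. The O–O bond of 17 is reduced with thiourea (MeOH, rt) to the cis ene-diol (1R,4R)-2-bromo-4-[(1S,4S)-4-bromo-3,3-dimethylcyclohexyl]-1-methylcyclohex-2-ene-1,4-diol F1. F1 is hydrogenated with [Ir(cod)(PCy3)(py)]PF6 and H2 in CH2Cl2; both tertiary allylic hydroxyls lie on one ring face and should direct H2 to that face, so bromine ends trans to them in (1R,2R,4S)-2-bromo-4-[(1S,4S)-4-bromo-3,3-dimethylcyclohexyl]-1-methylcyclohexane-1,4-diol F2. F2 is then closed with catalytic camphorsulfonic acid (CH2Cl2, 0 °C): ionisation at the bromine-free carbinol carbon C4 and capture by the C1 hydroxyl on the same face give 20, the way 1,4-cineole forms from cis-1,4-terpin. This path also avoids the phosphine step.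

Step 12. The ene reaction at the allylic positions may compete, or the brominated diene may add singlet oxygen too slowly, and the facial bias may be negligible. The fallback sets out from 16 and comes back at 17. It replaces singlet oxygen by a radical-cation chain oxygenation with ground-state O2: tris(4-bromophenyl)aminium hexachloroantimonate (5 mol %), O2, CH2Cl2, −78 °C. This [4+2] oxygenation is known for 1,3-dienes such as ergosteryl acetate, forms the same two C–O bonds without an ene pathway, and the low temperature may sharpen any facial preference. It makes no new compound (F0).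

Step 5. Elimination to the cyclohexene or a 1,2-methyl shift may outrun substitution at the carbinol carbon next to the quaternary centre. The fallback sets out from 6 and comes back at 7. The alcohol is converted into (1R,4S)-4-[methoxy(methyl)carbamoyl]-2,2-dimethylcyclohexyl trifluoromethanesulfonate F3 (Tf2O, 2,6-lutidine, CH2Cl2, −78 °C). The isolated sulfonate is then displaced with tetrabutylammonium bromide in toluene (−20 °C → rt), an SN2 reaction with inversion by a soluble, weakly basic bromide source, which gives 7.

**Further compounds**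
F1 | step 13 | (1R,4R)-2-bromo-4-[(1S,4S)-4-bromo-3,3-dimethylcyclohexyl]-1-methylcyclohex-2-ene-1,4-diol | CC1(C)C[C@@H]([C@]2(O)CC[C@@](C)(O)C(Br)=C2)CC[C@@H]1Br
F2 | step 13 | (1R,2R,4S)-2-bromo-4-[(1S,4S)-4-bromo-3,3-dimethylcyclohexyl]-1-methylcyclohexane-1,4-diol | CC1(C)C[C@@H]([C@]2(O)CC[C@@](C)(O)[C@H](Br)C2)CC[C@@H]1Br
F0 | step 12 | none | none
F3 | step 5 | (1R,4S)-4-[methoxy(methyl)carbamoyl]-2,2-dimethylcyclohexyl trifluoromethanesulfonate | CC1(C)C[C@@H](C(=O)N(C)OC)CC[C@H]1OS(=O)(=O)C(F)(F)F
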